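## Structural features

The target is a spiro[5.5]undecane in which cyclohexane rings A and B share the quaternary carbon C6. Ring A reads, from C6: C5 with an exocyclic methylene, C4H2, C3 with a secondary hydroxyl, C2 with bromine, and the gem-dimethyl carbon C1, which is bonded back to C6, so two fully substituted carbons are neighbours. Ring B reads, from C6: C7H2, C8 with chlorine, the methyl carbinol C9 (para to C6), C10H2 and C11H2. The five stereocentres form two vicinal pairs, C2/C3 (bromine cis to hydroxyl) and C8/C9 (chlorine cis to hydroxyl, trans to methyl), which are linked only through C6; C6 is stereogenic solely because ring B is substituted on one arm. Sensitive groups are the two β-halo alcohols (epoxide formation, semipinacol shifts, loss of HX), the tertiary alcohol, and the 1,1-disubstituted alkene next to a quaternary carbon. The real difficulty is the C1–C6 junction of two quaternary carbons together with absolute control at C6, to which no adjacent stereocentre can relay information. The key step exploits that ring B has oxygen at C9 para to C6 and that C6 bears a 2-propenyl-type unit (C5, its methylene and C4). This is what a 1-vinylcyclohex-3-en-1-ol leaves after an oxy-Cope shift: the old ring alkene carbon becomes C6, the vinyl carbons become C7 and C8, and the carbinol carbon becomes C9.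

## Logic of the disconnections

24 to 23: the C3–C4 bond of ring A is cut. A homoallylic alcohol with an exocyclic methylene is the retron of a carbonyl-ene closure, so ring A and the C3 stereocentre disappear together. The forward step must pass through a chair with the carbonyl axial and bromine equatorial, and the Lewis acid must spare both halides and the tertiary alcohol.

23 to 22: the C2–Br bond is cut. Bromine is placed on an open-chain aldehyde, where only one α-position exists. The forward step needs reagent control that overrides the remote stereocentres, and a bromo aldehyde that is used before it epimerises.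

22 to 21 to 20: the aldehyde is traced back to a silyl-protected primary alcohol. The carbonyl is kept masked while the isopropenyl group sits next to it, and it is released without acid.

20 to 19: the C9–CH3 bond is cut, giving an α-chloro ketone. The forward addition must deliver methyl from the equatorial side so that hydroxyl ends up cis to chlorine.

19 to 18: the C8–Cl bond is cut, giving a regiodefined silyl enol ether. The forward step must keep the enol regiochemistry and end with the equatorial chloride.

18 to 15 (through 17 and 16): the C6–C7 bond is cut and the bond between the carbinol carbon and the allylic ring CH2 of 15 is re-formed. The spiro quaternary carbon next to CMe2 becomes a trigonal alkene carbon, ring B becomes the older cyclohexene, and the configuration of C6 is traced to one carbinol stereocentre. The forward step needs a suprafacial [3,3] shift through a boat, no fragmentation or [1,3] shift, and enolate capture before proton exchange.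

15 to 14 to 13: vinyl is traced to formyl, hydroxyl to a benzoate, and the ring methyl to a chloromethyl group. The chloromethyl group is an electronically silent placeholder that lets the tert-alkyl group alone steer the cycloaddition, and it is reduced in the same operation that frees the alcohol.

13 to 9 and 12: the two ring bonds flanking the carbinol carbon and its CH2 neighbour are cut (Diels–Alder). The ring and its only stereocentre form together. The forward step needs the oxygenated carbon para to the tert-alkyl-bearing carbon and one enantiomer.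

9 to 8 to 4 and 5: the central diene bond is cut between two alkenyl carbons (cross-coupling), and the chloride is traced to an allylic alcohol. Each half is a simple 1,1-disubstituted alkenyl unit.

4 to 3 to 2 to 1: the enol triflate comes from a methyl ketone that can enolise on one side only, and the ketone comes from a lactone and a methyl nucleophile. The forward addition must stop at the ketone stage.

12 to 11 to 10: the acyloxy enal is traced to the enol benzoate of a cyclic ketone, from which acetone is lost by cycloreversion.

## Other disconnections considered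

Alternative 1: the cut is the C5–C6 bond. A para-substituted anisole carrying the ring-A chain with a terminal alkyne, A1, would be activated by a π-acid such as Ph3PAuNTf2. The arene carbon para to methoxy would attack the internal alkyne carbon (6-exo-dig, ipso) to give the spiro cyclohexadienone A2 after loss of the O-methyl group.
- In its favour: C2 and C3 are set on an open chain, and the quaternary carbon, ring A and the exocyclic methylene appear in one step. Ipso-cyclisations of p-methoxyaryl alkynes are an established reaction class, so on precedent this alternative is the better of the two.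
- Against it: in A2 ring B is a symmetric dienone and C6 is not yet stereogenic. Its configuration would have to come from telling apart two diastereotopic enone arms under remote control from ring A, followed by selective reduction, chlorination and methyl addition. Attack by the ortho carbon is a competing pathway.
- Comparison: both plans form the hindered bond to C6 intramolecularly and are equal on that point. The chosen plan fixes C6 by stereospecific transfer from 15, whereas here it rests on a diastereotopic-group selection. The step count to A2 would be similar to that to 18, but the way from A2 to 24 is longer.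

Alternative 2: the cut is the C4–C5 bond. The alkynyl β-keto ester A3, with ring B as a symmetric ketal, would undergo a Conia-ene closure (InCl3-type or cationic phosphine–gold catalysis). The enol carbon would add to the internal alkyne carbon to give the ring-A β-keto ester A4 with the exocyclic methylene.
- In its favour: the catalysis is mild and well precedented for methylidene rings, and the key step has no stereochemical demand. The C3 hydroxyl would later come from hydride reduction of a 2-bromo ketone flanked by the gem-dimethyl carbon, a reliably cis-selective operation; on that point the alternative is the equal or the better of the ene closure.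
- Against it: the C1–C6 bond and the ethynyl-bearing quaternary carbon must already exist in A3, so the key step does not address the hardest bond. The bromine-bearing carbon lies next to an enolisable dicarbonyl unit and may epimerise. The ester must be removed afterwards, and ring B must be desymmetrised late, with C6 defined only by a remote preference for one α-carbon.
- Comparison: better mechanistic precedent, but weaker on structure (C6 control) and on step economy than the chosen plan.

Alternative 3: the cut is the C5–C6 bond together with the first bond of a ring-B arm. Irradiation of the enolised 1,3-diketone A5, which carries a 1,1-disubstituted alkene, would give an intramolecular [2+2] adduct. Its retro-aldol opening would give the 1,5-diketone A6, with the ring-A ketone and two different arms on C6.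
- In its favour: ring A, the quaternary carbon and both ring-B arms arise in one operation, and C6 is stereogenic from that moment. More of the skeleton is built in the key step than in the chosen plan, and on that count the alternative is the better.
- Against it: a cyclobutane must form between two fully substituted carbons beside CMe2. Facial control comes only from the remote C2/C3 substituents, and the C–Br bond is exposed to photolysis. Afterwards a hindered ring-A ketone with a β-silyloxy group must be methylenated, and ring B must be built by aldol condensation and then converted into the cis chlorohydrin.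
- Comparison: the chosen plan is stronger on control at C6 (chirality transfer against substrate-biased photocycloaddition) and shorter after the key step. The two are equal in that each rests on a key step without direct precedent on this substrate type.

Key step: step 11

Remark on the design: the stereodescriptors of 15 and 18 are consistent with suprafacial transfer and map onto C6 of 24, so the disconnection is kept unchanged. Two things are improved: the ring-A chain ends in a silyl ether and not in an acetal (an acetal would meet the acid catalyst of step 8 and would need acid hydrolysis next to the isopropenyl group), and the ring methyl of 15 enters as a chloromethyl group, because a diene with methyl and tert-alkyl on its inner carbons would give the cycloaddition no regiochemical bias.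

Assumption: the facial sense of the ammonium-salt catalyst of step 8 with diene 9 is taken by analogy with simple dienes; the antipode that leads to (S)-13 is the one meant.

## Route

Step 1
Reactants: 1 3,3-dimethyldihydrofuran-2(3H)-one
Product: 2 5-hydroxy-3,3-dimethylpentan-2-one
Conditions: MeLi (1.05 equiv), THF, −78 °C; aq. NH4Cl
Reagents that add atoms: methyllithium, [Li]C
Why: Addition of an organolithium to a lactone stops at the tetrahedral lithium lactolate at low temperature and gives the hydroxy ketone on work-up; the α-quaternary carbon further retards a second addition.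

Step 2
Reactants: 2 5-hydroxy-3,3-dimethylpentan-2-one
Product: 3 5-[(tert-butyldimethylsilyl)oxy]-3,3-dimethylpentan-2-one
Conditions: TBSCl, imidazole, DMF, 23 °C
Reagents that add atoms: tert-butyldimethylsilyl chloride, CC(C)(C)[Si](C)(C)Cl
Why: Silylation of the primary hydroxyl traps the open-chain tautomer of the hydroxy ketone; the silyl ether survives bases, hydrides and the acid catalyst used later and is removed without protic acid.

Step 3
Reactants: 3 5-[(tert-butyldimethylsilyl)oxy]-3,3-dimethylpentan-2-one
Product: 4 5-[(tert-butyldimethylsilyl)oxy]-3,3-dimethylpent-1-en-2-yl trifluoromethanesulfonate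
Conditions: KHMDS, THF, −78 °C; PhNTf2, −78 to 0 °C
Reagents that add atoms: N-phenylbis(trifluoromethanesulfonimide), O=S(=O)(N(c1ccccc1)S(=O)(=O)C(F)(F)F)C(F)(F)F
Why: Enol triflate formation by O-sulfonylation of the potassium enolate; the ketone can enolise only toward its methyl group, so a single alkenyl triflate is possible.

Step 4
Reactants: 4 5-[(tert-butyldimethylsilyl)oxy]-3,3-dimethylpent-1-en-2-yl trifluoromethanesulfonate; 5 2-bromoprop-2-en-1-ol
Product: 8 6-[(tert-butyldimethylsilyl)oxy]-4,4-dimethyl-2,3-dimethylidenehexan-1-ol, via dilithium alkoxide 6 (not isolated), via alkenylzinc chloride 7 (not isolated)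
Conditions: 5, t-BuLi (3.0 equiv), Et2O, −78 to 0 °C; ZnCl2, THF; then 4, Pd(PPh3)4 (5 mol%), THF, 23–45 °C
Reagents that add atoms: none
Why: Negishi cross-coupling of an alkenyl triflate with an alkenylzinc reagent made by bromine–lithium exchange and transmetalation; it joins the two trigonal carbons of the diene and brings in the oxygenated one-carbon arm.

Step 5
Reactants: 8 6-[(tert-butyldimethylsilyl)oxy]-4,4-dimethyl-2,3-dimethylidenehexan-1-ol
Product: 9 tert-butyl[(6-chloro-3,3-dimethyl-4,5-dimethylidenehexyl)oxy]dimethylsilane
Conditions: PPh3, NCS, CH2Cl2, −20 to 23 °C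
Reagents that add atoms: N-chlorosuccinimide, O=C1CCC(=O)N1Cl
Why: Appel-type chlorination of a primary allylic alcohol through the alkoxyphosphonium salt; direct and allylic substitution give the same product here because both ends of the allyl unit are CH2.

Step 6
Reactants: 10 2,2-dimethyl-1,3-dioxan-5-one
Product: 11 2,2-dimethyl-4H-1,3-dioxin-5-yl benzoate
Conditions: KHMDS, THF, −78 °C; BzCl, −78 to 0 °C
Reagents that add atoms: benzoyl chloride, O=C(Cl)c1ccccc1
Why: O-acylation of a potassium enolate with a hard acyl chloride gives the enol benzoate.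

Step 7
Reactants: 11 2,2-dimethyl-4H-1,3-dioxin-5-yl benzoate
Product: 12 1-formylethenyl benzoate (2-benzoyloxyacrolein)
Conditions: toluene, 115 °C, acetone distilled off; used as a solution
Reagents that add atoms: none
Why: Thermal retro-hetero-Diels–Alder cycloreversion of the 4H-1,3-dioxin expels acetone and unveils the 2-acyloxy enal.

Step 8
Reactants: 9 tert-butyl[(6-chloro-3,3-dimethyl-4,5-dimethylidenehexyl)oxy]dimethylsilane; 12 1-formylethenyl benzoate
Product: 13 (1S)-3-(chloromethyl)-1-formyl-4-{4-[(tert-butyldimethylsilyl)oxy]-2-methylbutan-2-yl}cyclohex-3-en-1-yl benzoate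
Conditions: (S)-1,1'-binaphthyl-2,2'-diamine (10 mol%), Tf2NH (19 mol%), EtCN, −40 to −20 °C
Reagents that add atoms: none
Why: Enantioselective Diels–Alder reaction of an α-acyloxyacrolein activated as its aldiminium ion by a chiral primary ammonium salt; the catalyst shields one face of the dienophile and so sets C1. The tert-alkyl group is the only donor substituent of the diene (the chloromethyl arm is not a donor), so the β-carbon of the enal bonds to the terminus next to the tert-alkyl carbon and the oxygenated carbon ends up para to it.

Step 9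
Reactants: 13 (1S)-3-(chloromethyl)-1-formyl-4-{4-[(tert-butyldimethylsilyl)oxy]-2-methylbutan-2-yl}cyclohex-3-en-1-yl benzoate
Product: 14 (1S)-3-(chloromethyl)-1-ethenyl-4-{4-[(tert-butyldimethylsilyl)oxy]-2-methylbutan-2-yl}cyclohex-3-en-1-yl benzoate
Conditions: Ph3PCH3Br, KHMDS, THF, 0 °C; then 13, −78 to 0 °C
Reagents that add atoms: methylidenetriphenylphosphorane, C=P(c1ccccc1)(c1ccccc1)c1ccccc1
Why: Wittig methylenation of a non-enolisable aldehyde; at low temperature the aldehyde reacts much faster with the ylide than the benzoate or the allylic chloride.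

Step 10
Reactants: 14 (1S)-3-(chloromethyl)-1-ethenyl-4-{4-[(tert-butyldimethylsilyl)oxy]-2-methylbutan-2-yl}cyclohex-3-en-1-yl benzoate
Product: 15 (1S)-4-{4-[(tert-butyldimethylsilyl)oxy]-2-methylbutan-2-yl}-1-ethenyl-3-methylcyclohex-3-en-1-ol
Conditions: LiBHEt3 (4 equiv), THF, 0 to 23 °C; aq. NH4Cl
Reagents that add atoms: none
Why: Hydride reduction cleaves the tertiary benzoate and displaces the primary allylic chloride by direct substitution (the allylic alternative would need attack at a fully substituted carbon), so the placeholder becomes the ring methyl without a separate step; the stereocentre is untouched.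

Step 11
Reactants: 15 (1S)-4-{4-[(tert-butyldimethylsilyl)oxy]-2-methylbutan-2-yl}-1-ethenyl-3-methylcyclohex-3-en-1-ol
Product: 18 tert-butyldimethyl{3-methyl-3-[(1S)-1-(prop-1-en-2-yl)-4-(trimethylsilyloxy)cyclohex-3-en-1-yl]butoxy}silane, via potassium alkoxide 16 (not isolated), via potassium enolate 17 (not isolated)
Conditions: KH (1.3 equiv), 18-crown-6 (1.3 equiv), THF, 0 to 50 °C; then −78 °C, TMSCl/Et3N; pentane, filtration
Reagents that add atoms: chlorotrimethylsilane, C[Si](C)(C)Cl
Why: Proposed new method: with the ring atoms of 15 counted from the carbinol carbon, deprotonation gives alkoxide 16, whose C1–C2 bond is weakened, so that in a concerted [3,3] shift the vinyl terminus bonds to C4 while C1–C2 breaks; this gives enolate 17 with its double bond on the arm that carries the new bond, and O-silylation fixes that regiochemistry in 18. The closest known reaction type is the anionic oxy-Cope rearrangement of cyclic 3-hydroxy-1,5-dienes forced through boat transition states (2-vinylbicyclo[2.2.2]oct-5-en-2-ols); a monocyclic 1-vinylcyclohex-3-enol whose ring alkene is the second π-component has not been shown to react this way. Ring B closes in the sigmatropic event itself: the six reacting atoms are held in a boat by the C5–C6 bridge, a bicyclo[2.2.2]octane-like transition state, and no separate cyclisation follows. The one new stereocentre, the spiro carbon, is set by suprafacial chirality transfer from C1, because the vinyl group can reach C4 only on the ring face it occupies, so (S)-15 should give (S)-18. The selectivity needed is the [3,3] shift over a [1,3] shift and over fragmentation into an enone and an allyl anion; relief of strain in the tetrasubstituted alkene (methyl cis to tert-alkyl) and the stability of the enolate favour it, and recombination of a fragmented pair at C4 would give the same constitution. Silylation at low temperature before any proton source is present prevents enolate equilibration.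

Step 12
Reactants: 18 tert-butyldimethyl{3-methyl-3-[(1S)-1-(prop-1-en-2-yl)-4-(trimethylsilyloxy)cyclohex-3-en-1-yl]butoxy}silane
Product: 19 (2S,4S)-4-{4-[(tert-butyldimethylsilyl)oxy]-2-methylbutan-2-yl}-2-chloro-4-(prop-1-en-2-yl)cyclohexan-1-one
Conditions: NCS, THF, −78 to 0 °C; then LiCl, DMF, 23 °C
Reagents that add atoms: N-chlorosuccinimide, O=C1CCC(=O)N1Cl
Why: Electrophilic chlorination of a silyl enol ether puts chlorine on the carbon fixed in step 11. The tert-alkyl group locks the chair with itself equatorial and isopropenyl axial, so the chloride cis to the tert-alkyl group is equatorial and preferred (its epimer would be syn-axial to isopropenyl), and chloride exchange funnels any epimer to it.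

Step 13
Reactants: 19 (2S,4S)-4-{4-[(tert-butyldimethylsilyl)oxy]-2-methylbutan-2-yl}-2-chloro-4-(prop-1-en-2-yl)cyclohexan-1-one
Product: 20 (1R,2S,4S)-4-{4-[(tert-butyldimethylsilyl)oxy]-2-methylbutan-2-yl}-2-chloro-1-methyl-4-(prop-1-en-2-yl)cyclohexan-1-ol
Conditions: MeTi(OiPr)3 (2.5 equiv), Et2O, −40 to 0 °C; aq. NH4Cl
Reagents that add atoms: methyltitanium triisopropoxide, C[Ti](OC(C)C)(OC(C)C)OC(C)C
Why: Carbonyl addition of a non-basic methyltitanium reagent, which attacks cyclohexanones from the equatorial side; this gives the axial hydroxyl cis to the equatorial chloride and trans methyl, without enolising the ketone or displacing the α-chloride.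

Step 14
Reactants: 20 (1R,2S,4S)-4-{4-[(tert-butyldimethylsilyl)oxy]-2-methylbutan-2-yl}-2-chloro-1-methyl-4-(prop-1-en-2-yl)cyclohexan-1-ol
Product: 21 (1R,2S,4S)-2-chloro-4-(4-hydroxy-2-methylbutan-2-yl)-1-methyl-4-(prop-1-en-2-yl)cyclohexan-1-ol
Conditions: HF·pyridine, pyridine, THF, 0 to 23 °C
Reagents that add atoms: none
Why: Fluoride-driven cleavage of the primary silyl ether under buffered conditions that leave the cis chlorohydrin, the tertiary alcohol and the alkene alone.

Step 15
Reactants: 21 (1R,2S,4S)-2-chloro-4-(4-hydroxy-2-methylbutan-2-yl)-1-methyl-4-(prop-1-en-2-yl)cyclohexan-1-ol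
Product: 22 3-[(1S,3S,4R)-3-chloro-4-hydroxy-4-methyl-1-(prop-1-en-2-yl)cyclohexyl]-3-methylbutanal
Conditions: 2,2,6,6-tetramethylpiperidin-1-oxyl (10 mol%), PhI(OAc)2, CH2Cl2, 23 °C
Reagents that add atoms: none
Why: Oxoammonium-mediated oxidation of the primary alcohol to the aldehyde; the tertiary alcohol cannot be oxidised and no strong acid is present that could trigger closure onto the isopropenyl group.

Step 16
Reactants: 22 3-[(1S,3S,4R)-3-chloro-4-hydroxy-4-methyl-1-(prop-1-en-2-yl)cyclohexyl]-3-methylbutanal
Product: 23 (2S)-2-bromo-3-[(1S,3S,4R)-3-chloro-4-hydroxy-4-methyl-1-(prop-1-en-2-yl)cyclohexyl]-3-methylbutanal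
Conditions: (S)-2-{bis[3,5-bis(trifluoromethyl)phenyl][(trimethylsilyl)oxy]methyl}pyrrolidine (20 mol%), 4,4-dibromo-2,6-di-tert-butylcyclohexa-2,5-dien-1-one (1.1 equiv), PhCO2H (20 mol%), CH2Cl2/pentane, −40 °C; cold filtration through silica, used at once
Reagents that add atoms: 4,4-dibromo-2,6-di-tert-butylcyclohexa-2,5-dien-1-one, O=C1C(C(C)(C)C)=CC(Br)(Br)C=C1C(C)(C)C
Why: Enamine-catalysed electrophilic α-bromination of an aldehyde; the bulky group of the (S)-catalyst covers one face of the E-enamine and bromine enters from the other, which corresponds to (S) at the new stereocentre. The β-carbon is quaternary, so no elimination to an enal can follow.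

Step 17
Reactants: 23 (2S)-2-bromo-3-[(1S,3S,4R)-3-chloro-4-hydroxy-4-methyl-1-(prop-1-en-2-yl)cyclohexyl]-3-methylbutanal
Product: 24 (2S,3R,6S,8S,9R)-2-bromo-8-chloro-1,1,9-trimethyl-5-methylidenespiro[5.5]undecane-3,9-diol
Conditions: Me2AlCl (2.5 equiv), CH2Cl2, −78 to −40 °C; aq. potassium sodium tartrate
Reagents that add atoms: none
Why: Lewis-acid-promoted intramolecular carbonyl-ene reaction with the tether on the central carbon of the ene unit: the isopropenyl CH2 bonds to the aldehyde carbon while a methyl hydrogen passes to oxygen, closing ring A with the exocyclic methylene. The concerted hydrogen transfer needs the carbonyl axial in a chair, and the chair with bromine equatorial also avoids a syn-axial contact with ring B, so the hydroxyl should come out cis to bromine. One equivalent of Me2AlCl is consumed by the tertiary hydroxyl.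

## Compound list

1 | 3,3-dimethyldihydrofuran-2(3H)-one | CC1(C)CCOC1=O | starting material
2 | 5-hydroxy-3,3-dimethylpentan-2-one | CC(=O)C(C)(C)CCO | intermediate
3 | 5-[(tert-butyldimethylsilyl)oxy]-3,3-dimethylpentan-2-one | CC(=O)C(C)(C)CCO[Si](C)(C)C(C)(C)C | intermediate
4 | 5-[(tert-butyldimethylsilyl)oxy]-3,3-dimethylpent-1-en-2-yl trifluoromethanesulfonate | C=C(OS(=O)(=O)C(F)(F)F)C(C)(C)CCO[Si](C)(C)C(C)(C)C | intermediate
5 | 2-bromoprop-2-en-1-ol | C=C(Br)CO | starting material
6 | lithium 2-lithioprop-2-en-1-olate | [Li]OCC(=C)[Li] | intermediate (not isolated)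
7 | lithium 2-(chlorozincio)prop-2-en-1-olate | [Li]OCC(=C)[Zn]Cl | intermediate (not isolated)
8 | 6-[(tert-butyldimethylsilyl)oxy]-4,4-dimethyl-2,3-dimethylidenehexan-1-ol | C=C(CO)C(=C)C(C)(C)CCO[Si](C)(C)C(C)(C)C | intermediate
9 | tert-butyl[(6-chloro-3,3-dimethyl-4,5-dimethylidenehexyl)oxy]dimethylsilane | C=C(CCl)C(=C)C(C)(C)CCO[Si](C)(C)C(C)(C)C | intermediate
10 | 2,2-dimethyl-1,3-dioxan-5-one | CC1(C)OCC(=O)CO1 | starting material
11 | 2,2-dimethyl-4H-1,3-dioxin-5-yl benzoate | CC1(C)OCC(OC(=O)c2ccccc2)=CO1 | intermediate
12 | 1-formylethenyl benzoate (2-benzoyloxyacrolein) | C=C(C=O)OC(=O)c1ccccc1 | intermediate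
13 | (1S)-3-(chloromethyl)-1-formyl-4-{4-[(tert-butyldimethylsilyl)oxy]-2-methylbutan-2-yl}cyclohex-3-en-1-yl benzoate | O=C[C@]1(OC(=O)c2ccccc2)CCC(C(C)(C)CCO[Si](C)(C)C(C)(C)C)=C(CCl)C1 | intermediate
14 | (1S)-3-(chloromethyl)-1-ethenyl-4-{4-[(tert-butyldimethylsilyl)oxy]-2-methylbutan-2-yl}cyclohex-3-en-1-yl benzoate | C=C[C@]1(OC(=O)c2ccccc2)CCC(C(C)(C)CCO[Si](C)(C)C(C)(C)C)=C(CCl)C1 | intermediate
15 | (1S)-4-{4-[(tert-butyldimethylsilyl)oxy]-2-methylbutan-2-yl}-1-ethenyl-3-methylcyclohex-3-en-1-ol | C=C[C@]1(O)CCC(C(C)(C)CCO[Si](C)(C)C(C)(C)C)=C(C)C1 | intermediate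
16 | potassium (1S)-4-{4-[(tert-butyldimethylsilyl)oxy]-2-methylbutan-2-yl}-1-ethenyl-3-methylcyclohex-3-en-1-olate | C=C[C@]1([O-])CCC(C(C)(C)CCO[Si](C)(C)C(C)(C)C)=C(C)C1.[K+] | intermediate (not isolated)
17 | potassium (4S)-4-{4-[(tert-butyldimethylsilyl)oxy]-2-methylbutan-2-yl}-4-(prop-1-en-2-yl)cyclohex-1-en-1-olate | CC(C)(CCO[Si](C)(C)C(C)(C)C)[C@@]1(C(C)=C)CCC([O-])=CC1.[K+] | intermediate (not isolated)
18 | tert-butyldimethyl{3-methyl-3-[(1S)-1-(prop-1-en-2-yl)-4-(trimethylsilyloxy)cyclohex-3-en-1-yl]butoxy}silane | CC(C)(CCO[Si](C)(C)C(C)(C)C)[C@@]1(C(C)=C)CCC(O[Si](C)(C)C)=CC1 | intermediate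
19 | (2S,4S)-4-{4-[(tert-butyldimethylsilyl)oxy]-2-methylbutan-2-yl}-2-chloro-4-(prop-1-en-2-yl)cyclohexan-1-one | CC(C)(CCO[Si](C)(C)C(C)(C)C)[C@@]1(C(C)=C)CCC(=O)[C@@H](Cl)C1 | intermediate
20 | (1R,2S,4S)-4-{4-[(tert-butyldimethylsilyl)oxy]-2-methylbutan-2-yl}-2-chloro-1-methyl-4-(prop-1-en-2-yl)cyclohexan-1-ol | CC(C)(CCO[Si](C)(C)C(C)(C)C)[C@@]1(C(C)=C)CC[C@@](C)(O)[C@@H](Cl)C1 | intermediate
21 | (1R,2S,4S)-2-chloro-4-(4-hydroxy-2-methylbutan-2-yl)-1-methyl-4-(prop-1-en-2-yl)cyclohexan-1-ol | CC(C)(CCO)[C@@]1(C(C)=C)CC[C@@](C)(O)[C@@H](Cl)C1 | intermediate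
22 | 3-[(1S,3S,4R)-3-chloro-4-hydroxy-4-methyl-1-(prop-1-en-2-yl)cyclohexyl]-3-methylbutanal | CC(C)(CC=O)[C@@]1(C(C)=C)CC[C@@](C)(O)[C@@H](Cl)C1 | intermediate
23 | (2S)-2-bromo-3-[(1S,3S,4R)-3-chloro-4-hydroxy-4-methyl-1-(prop-1-en-2-yl)cyclohexyl]-3-methylbutanal | CC(C)([C@H](Br)C=O)[C@@]1(C(C)=C)CC[C@@](C)(O)[C@@H](Cl)C1 | intermediate
24 | (2S,3R,6S,8S,9R)-2-bromo-8-chloro-1,1,9-trimethyl-5-methylidenespiro[5.5]undecane-3,9-diol | C=C1C[C@@H](O)[C@@H](Br)C(C)(C)[C@]12CC[C@@](C)(O)[C@@H](Cl)C2 | target

## Step count and least certain steps

Total step count: 17. Longest linear sequence: 15 steps (steps 1–5 and 8–17, from 1 to 24); steps 6 and 7 form the two-step branch to 12.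

Step 11 (key step, carries the new-method label).
- What may go wrong: the alkoxide may break heterolytically at the allylic bond faster than the boat [3,3] transition state is reached, because bonding at the fully substituted alkene carbon beside CMe2 is sterically costly. The hindered allyl anion would then be protonated, or would recombine at its primary end (a net [1,3] shift to an eight-membered ketone). Proton exchange during capture would also scramble the enolate.
- Fallback (known chemistry only), from 4, returning at 19:
 - Reductive carbonylation of 4 (CO, Bu3SnH, Pd(PPh3)4) should give 2-{4-[(tert-butyldimethylsilyl)oxy]-2-methylbutan-2-yl}prop-2-enal F1.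
 - A catalytic asymmetric Diels–Alder reaction of F1 with 2-(triisopropylsilyloxy)buta-1,3-diene F2 (from but-3-en-2-one, iPr3SiOTf and Et3N) would follow. The catalyst is the Tf2NH-protonated B-(o-tolyl) oxazaborolidine derived from diphenylprolinol, in the antipode that gives the (1R) adduct. The product should be (1R)-1-{4-[(tert-butyldimethylsilyl)oxy]-2-methylbutan-2-yl}-4-(triisopropylsilyloxy)cyclohex-3-ene-1-carbaldehyde F3, with the enol ether already on the correct arm by the para rule.
 - MeMgBr would convert F3 into the secondary alcohol 1-[(1R)-1-{4-[(tert-butyldimethylsilyl)oxy]-2-methylbutan-2-yl}-4-(triisopropylsilyloxy)cyclohex-3-en-1-yl]ethan-1-ol F4.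
 - Dess–Martin oxidation would give the methyl ketone 1-[(1R)-1-{4-[(tert-butyldimethylsilyl)oxy]-2-methylbutan-2-yl}-4-(triisopropylsilyloxy)cyclohex-3-en-1-yl]ethan-1-one F5.
 - Methylenation with Cp2TiMe2 would give the triisopropylsilyl enol ether tert-butyldimethyl{3-methyl-3-[(1S)-1-(prop-1-en-2-yl)-4-(triisopropylsilyloxy)cyclohex-3-en-1-yl]butoxy}silane F6.
 - NCS followed by LiCl in DMF would turn F6 into 19.

Step 8.
- What may go wrong: the cycloaddition may be slow because the diene must reach its s-cis form against eclipsing of the tert-alkyl and chloromethyl groups. Regio- and enantiocontrol may erode at the higher temperature then needed, and the amine catalyst may be alkylated by the allylic chloride.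
- Fallback, from 9, returning at 15:
 - An auxiliary-controlled cycloaddition (toluene, 80–100 °C, or Et2AlCl at low temperature) with the lactic-acid-derived dienophile (R)-2-tert-butyl-5-methylidene-1,3-dioxolan-4-one F7 would be used; the diene adds to the face remote from tert-butyl. It should give the spiro adduct (2R,5S)-2-tert-butyl-7-(chloromethyl)-8-{4-[(tert-butyldimethylsilyl)oxy]-2-methylbutan-2-yl}-1,3-dioxaspiro[4.5]dec-7-en-4-one F8.
 - LiAlH4 would reduce the lactone acetal and the chloromethyl group in one operation to the diol (1S)-4-{4-[(tert-butyldimethylsilyl)oxy]-2-methylbutan-2-yl}-1-(hydroxymethyl)-3-methylcyclohex-3-en-1-ol F9.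
 - Oxidation of the primary alcohol (2,2,6,6-tetramethylpiperidin-1-oxyl, PhI(OAc)2) would give (1S)-4-{4-[(tert-butyldimethylsilyl)oxy]-2-methylbutan-2-yl}-1-hydroxy-3-methylcyclohex-3-ene-1-carbaldehyde F10.
 - Wittig methylenation with excess ylide would give 15.

Step 16.
- What may go wrong: enamine formation at the neopentyl-type aldehyde may be slow, the intermediate iminium ion may be captured by the neighbouring isopropenyl group (cationic cyclisation), the catalyst may be mismatched with the existing stereocentres, and the bromo aldehyde may epimerise before use.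
- Fallback, from 22, returning at 23:
 - Pinnick oxidation (NaClO2, NaH2PO4, 2-methylbut-2-ene) would give 3-[(1S,3S,4R)-3-chloro-4-hydroxy-4-methyl-1-(prop-1-en-2-yl)cyclohexyl]-3-methylbutanoic acid F11.
 - The mixed pivalic anhydride and lithiated (S)-4-benzyloxazolidin-2-one would give the imide (4S)-4-benzyl-3-{3-[(1S,3S,4R)-3-chloro-4-hydroxy-4-methyl-1-(prop-1-en-2-yl)cyclohexyl]-3-methylbutanoyl}oxazolidin-2-one F12.
 - Its boron enolate (Bu2BOTf, iPr2NEt) and NBS would give, under auxiliary control, the (2S)-2-bromo imide F13.
 - LiBH4 would release (2S)-2-bromo-3-[(1S,3S,4R)-3-chloro-4-hydroxy-4-methyl-1-(prop-1-en-2-yl)cyclohexyl]-3-methylbutan-1-ol F14.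
 - Oxidation as in step 15 would give 23.

Step 17.
- What may go wrong: the axial carbonyl needed for the concerted closure is syn-axial to a methyl of the gem-dimethyl carbon, so a stepwise cationic closure may take over. That would bring loss of facial selectivity at the aldehyde carbon (hydroxyl equatorial), migration of the double bond into the ring, or chloride capture. The Lewis acid may also activate the chlorohydrin toward a semipinacol shift.
- Fallback, from 23, returning at 24:
 - Closure with the bulky methylaluminium bis(4-bromo-2,6-di-tert-butylphenoxide), which favours the equatorial alcohol, would be accepted as the C3 epimer (2S,3S,6S,8S,9R)-2-bromo-8-chloro-1,1,9-trimethyl-5-methylidenespiro[5.5]undecane-3,9-diol F15.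
 - Dess–Martin oxidation would give the bromo ketone (2S,6S,8S,9R)-2-bromo-8-chloro-9-hydroxy-1,1,9-trimethyl-5-methylidenespiro[5.5]undecan-3-one F16.
 - DIBAL-H at −78 °C would deliver hydride from the equatorial side, because the axial side is blocked by the axial methyl group, and so give the axial alcohol 24.

## Further compounds

F1 | step 11 | 2-{4-[(tert-butyldimethylsilyl)oxy]-2-methylbutan-2-yl}prop-2-enal | C=C(C=O)C(C)(C)CCO[Si](C)(C)C(C)(C)C
F2 | step 11 | 2-(triisopropylsilyloxy)buta-1,3-diene | C=CC(=C)O[Si](C(C)C)(C(C)C)C(C)C
F3 | step 11 | (1R)-1-{4-[(tert-butyldimethylsilyl)oxy]-2-methylbutan-2-yl}-4-(triisopropylsilyloxy)cyclohex-3-ene-1-carbaldehyde | CC(C)(CCO[Si](C)(C)C(C)(C)C)[C@@]1(C=O)CCC(O[Si](C(C)C)(C(C)C)C(C)C)=CC1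
F4 | step 11 | 1-[(1R)-1-{4-[(tert-butyldimethylsilyl)oxy]-2-methylbutan-2-yl}-4-(triisopropylsilyloxy)cyclohex-3-en-1-yl]ethan-1-ol (both carbinol epimers) | CC(C)(CCO[Si](C)(C)C(C)(C)C)[C@@]1(C(C)O)CCC(O[Si](C(C)C)(C(C)C)C(C)C)=CC1
F5 | step 11 | 1-[(1R)-1-{4-[(tert-butyldimethylsilyl)oxy]-2-methylbutan-2-yl}-4-(triisopropylsilyloxy)cyclohex-3-en-1-yl]ethan-1-one | CC(C)(CCO[Si](C)(C)C(C)(C)C)[C@@]1(C(C)=O)CCC(O[Si](C(C)C)(C(C)C)C(C)C)=CC1
F6 | step 11 | tert-butyldimethyl{3-methyl-3-[(1S)-1-(prop-1-en-2-yl)-4-(triisopropylsilyloxy)cyclohex-3-en-1-yl]butoxy}silane | CC(C)(CCO[Si](C)(C)C(C)(C)C)[C@@]1(C(C)=C)CCC(O[Si](C(C)C)(C(C)C)C(C)C)=CC1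
F7 | step 8 | (R)-2-tert-butyl-5-methylidene-1,3-dioxolan-4-one | C=C1O[C@@H](C(C)(C)C)OC1=O
F8 | step 8 | (2R,5S)-2-tert-butyl-7-(chloromethyl)-8-{4-[(tert-butyldimethylsilyl)oxy]-2-methylbutan-2-yl}-1,3-dioxaspiro[4.5]dec-7-en-4-one | O=C1O[C@H](C(C)(C)C)O[C@]12CCC(C(C)(C)CCO[Si](C)(C)C(C)(C)C)=C(CCl)C2
F9 | step 8 | (1S)-4-{4-[(tert-butyldimethylsilyl)oxy]-2-methylbutan-2-yl}-1-(hydroxymethyl)-3-methylcyclohex-3-en-1-ol | OC[C@]1(O)CCC(C(C)(C)CCO[Si](C)(C)C(C)(C)C)=C(C)C1
F10 | step 8 | (1S)-4-{4-[(tert-butyldimethylsilyl)oxy]-2-methylbutan-2-yl}-1-hydroxy-3-methylcyclohex-3-ene-1-carbaldehyde | O=C[C@]1(O)CCC(C(C)(C)CCO[Si](C)(C)C(C)(C)C)=C(C)C1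
F11 | step 16 | 3-[(1S,3S,4R)-3-chloro-4-hydroxy-4-methyl-1-(prop-1-en-2-yl)cyclohexyl]-3-methylbutanoic acid | CC(C)(CC(=O)O)[C@@]1(C(C)=C)CC[C@@](C)(O)[C@@H](Cl)C1
F12 | step 16 | (4S)-4-benzyl-3-{3-[(1S,3S,4R)-3-chloro-4-hydroxy-4-methyl-1-(prop-1-en-2-yl)cyclohexyl]-3-methylbutanoyl}oxazolidin-2-one | CC(C)(CC(=O)N2[C@@H](Cc3ccccc3)COC2=O)[C@@]1(C(C)=C)CC[C@@](C)(O)[C@@H](Cl)C1
F13 | step 16 | (4S)-4-benzyl-3-{(2S)-2-bromo-3-[(1S,3S,4R)-3-chloro-4-hydroxy-4-methyl-1-(prop-1-en-2-yl)cyclohexyl]-3-methylbutanoyl}oxazolidin-2-one | CC(C)([C@H](Br)C(=O)N2[C@@H](Cc3ccccc3)COC2=O)[C@@]1(C(C)=C)CC[C@@](C)(O)[C@@H](Cl)C1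
F14 | step 16 | (2S)-2-bromo-3-[(1S,3S,4R)-3-chloro-4-hydroxy-4-methyl-1-(prop-1-en-2-yl)cyclohexyl]-3-methylbutan-1-ol | CC(C)([C@H](Br)CO)[C@@]1(C(C)=C)CC[C@@](C)(O)[C@@H](Cl)C1
F15 | step 17 | (2S,3S,6S,8S,9R)-2-bromo-8-chloro-1,1,9-trimethyl-5-methylidenespiro[5.5]undecane-3,9-diol | C=C1C[C@H](O)[C@@H](Br)C(C)(C)[C@]12CC[C@@](C)(O)[C@@H](Cl)C2
F16 | step 17 | (2S,6S,8S,9R)-2-bromo-8-chloro-9-hydroxy-1,1,9-trimethyl-5-methylidenespiro[5.5]undecan-3-one | C=C1CC(=O)[C@@H](Br)C(C)(C)[C@]12CC[C@@](C)(O)[C@@H](Cl)C2
A1 | alternative 1 | 1-[(3S,4R)-3-bromo-4-[(tert-butyldimethylsilyl)oxy]-2-methylhept-6-yn-2-yl]-4-methoxybenzene | COc1ccc(cc1)C(C)(C)[C@H](Br)[C@H](O[Si](C)(C)C(C)(C)C)CC#C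
A2 | alternative 1 | (2S,3R)-2-bromo-3-[(tert-butyldimethylsilyl)oxy]-1,1-dimethyl-5-methylidenespiro[5.5]undeca-7,10-dien-9-one | C=C1C[C@@H](O[Si](C)(C)C(C)(C)C)[C@@H](Br)C(C)(C)C12C=CC(=O)C=C2
A3 | alternative 2 | tert-butyl (4S)-4-bromo-5-(8-ethynyl-1,4-dioxaspiro[4.5]decan-8-yl)-5-methyl-3-oxohexanoate | C#CC1(CCC2(CC1)OCCO2)C(C)(C)[C@H](Br)C(=O)CC(=O)OC(C)(C)C
A4 | alternative 2 | tert-butyl (4S)-4-bromo-3-hydroxy-5,5-dimethyl-1-methylidenespiro[5.5]undec-2-ene-2-carboxylate 9-(ethylene ketal) | C=C1C(C(=O)OC(C)(C)C)=C(O)[C@@H](Br)C(C)(C)C12CCC3(CC2)OCCO3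
A5 | alternative 3 | (6R,7S)-7-bromo-6-[(tert-butyldimethylsilyl)oxy]-10,10-dimethoxy-8,8-dimethyl-9-methylidenedecane-2,4-dione | CC(=O)CC(=O)C[C@@H](O[Si](C)(C)C(C)(C)C)[C@@H](Br)C(C)(C)C(=C)C(OC)OC
A6 | alternative 3 | (2S,4S,5R)-4-bromo-5-[(tert-butyldimethylsilyl)oxy]-2-(dimethoxymethyl)-3,3-dimethyl-2-(3-oxobutyl)cyclohexan-1-one | O=C1C[C@@H](O[Si](C)(C)C(C)(C)C)[C@@H](Br)C(C)(C)[C@@]1(CCC(C)=O)C(OC)OC
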